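## Structural features

The target 18 is a trans-dihydroflavonol. Aromatic ring A is fused along the C4a–C8a bond to a dihydropyranone ring C (O1, C2, C3, C4=O), and the 4-hydroxyphenyl ring B sits on C2. Ring A carries three different oxygen functions in a fixed order: the free 5-OH chelated to the C4 carbonyl, the 7-OMe and the ring oxygen O1. A prenyl chain sits at C8 between O1 and the 7-OMe. The only stereocentres, C2 (R) and C3 (R), are adjacent and trans, with the aryl group and the hydroxyl both equatorial. Several parts are fragile:
- the α-hydroxy ketone with its benzylic C2–O1 bond, which base can open, epimerise or dehydrogenate to the flavonol;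
- the trisubstituted prenyl alkene (acid, electrophiles, hydrogenation) and its C1'' methylene, which is benzylic and allylic at once (oxidants);
- the nucleophilic C6–H of ring A.

The real difficulty is to fix the absolute configuration of C2 and C3 while ring C is built regiospecifically on an unsymmetrical phloroglucinol ring, without a benzylic oxidation or strong acid near the prenyl group. The route exploits two facts. The atoms O1–C8a–C4a–C4 are the skeleton of the ortho-quinone methide of a salicylaldehyde, so C4 arrives already oxygenated. The trans C2-aryl/C3-oxygen pair is an (E)-alkene that carries ring B and a boron atom in place of O3.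

## Logic of the disconnections

**18 ⇒ 17.** The three O–Si bonds at O3, O5 and O4' are cut. The free phenols and the α-ketol are what make 18 sensitive to base and oxidants, so they are unveiled last and in one operation. The forward step needs a buffered, non-basic fluoride source so that C2 and C3 are not epimerised and the prenyl alkene sees no strong acid.

**17 ⇒ 16.** The C4 carbonyl is traced back to a C4 alcohol. This replaces a benzylic C–H oxidation, which would compete with the C1'' methylene, by a simple alcohol oxidation. The forward step needs an oxidant that ignores the electron-rich alkene and arene and does not expose C3 to base.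

**16 ⇒ 15.** The C4–OH bond is exchanged for a C4–OMe bond, because the ring-forming step delivers C4 as its methyl ether. The gain is that O3 and O4 are different from the moment they are made, so no diol has to be differentiated. The forward step is an ionisation at C4 under very mild acid; it needs a group on O3 that cannot take part as a neighbour.

**15 ⇒ 14.** The O3–Si bond is cut. Silylation must not use a silyl triflate, which could ionise the C4 ether.

**14 ⇒ 13.** The C3–O bond is traced back to a C3–B bond. Boron is an oxygen equivalent that makes the alkene partner a carbon nucleophile at C3. The forward oxidation must proceed with retention and leave the prenyl alkene alone.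

**13 ⇒ 5 + 9 + 10 (through 11 and 12).** O1–C2 and C3–C4 are cut, which removes ring C and all three stereocentres at once and leaves an aldehyde, an alkenylboronate and an orthoester. The forward step must control the orientation of the alkene (boron-bearing carbon to C4), keep the (E)-geometry as the trans relation, and select one face of the alkene through a chiral counter-anion. It must also spare the C–B bond, the prenyl group and the protecting groups.

**9 ⇒ 6 + 7 (through 8).** The C=C bond is cut; a one-carbon bis-boron unit and a purchasable aldehyde remain. The forward olefination must give the (E)-isomer.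

**5 ⇒ 4.** The O–Si bond at the unhindered phenol is cut. The forward step must distinguish the two hydroxyls ortho to the formyl group, one flanked by the prenyl chain and one by hydrogen.

**4 ⇒ 2 + 3.** The bond between the ring carbon and C1'' is cut. In 2 the two nucleophilic ring carbons are equivalent, so the position of the prenyl group is not in question. The forward step must favour C- over O-alkylation and stop after one alkylation.

**2 ⇒ 1.** The O–CH3 bond is cut. The forward step must methylate only the hydroxyl para to the formyl group.

## Other disconnections considered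

**Alternative 1:** The cut is the C4–C4a bond. In the forward direction the aryl ether acid A1 would be activated as its mixed anhydride with trifluoroacetic anhydride and would acylate the ring intramolecularly to give A2.
- In its favour: the ether tether leaves only one ring carbon within reach, since the other position ortho to the ether oxygen carries the prenyl chain, so the regiochemistry is enforced by structure.
- Better than the chosen plan on two points: C4 is formed directly at the ketone level, where the chosen plan needs an exchange and an oxidation; and both stereocentres exist before ring closure and can rest on established asymmetric oxidation chemistry, where the chosen plan relies on unproven enantiocontrol.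
- Equal or better on precedent: the ring closure is a known reaction type.
- Against it: a strongly electrophilic, acidic medium meets a trisubstituted alkene on a very electron-rich ring, so addition to or acylation of the prenyl group is a realistic side reaction. The activated α-acyloxy acid can lose its C3 configuration through enolisation. A1 requires an ether bond between a hindered ortho-prenyl phenol and a secondary benzylic carbon with clean inversion. A2 still carries a 5-O-methyl group that must be cleaved beside the 7-O-methyl group with a Lewis acid in the presence of the prenyl chain, followed by deacetylation of a base-sensitive ketol.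
- Step economy: the end game is shorter (two steps against five), but the preparation of A1 is longer, so the totals should be similar.

**Alternative 2:** The cuts are C8–C8a and C4a–C5, so ring A is made last. A Brassard-type diene A4 would add across the brominated alkene of the chiral pyranone A3. Loss of HBr, methanol and the silyl group would aromatise the adduct to A5.
- Better than the chosen plan on regiochemistry: the diene dictates the whole substitution pattern, and the free 5-OH, the 7-OMe and the prenyl group emerge already differentiated. The chosen plan needs two selective phenol manipulations for this.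
- Better on the end game: A5 needs only the cleavage of two acetals.
- Equal on new stereocentres: none is formed, since the new ring becomes aromatic.
- Against it: A3 has a stereocentre α to the ketone and a benzylic C2–O bond β to it, so the basic or thermal conditions needed for the aromatisation can epimerise C3 or open the ring. A4 bears the prenyl chain on its reacting terminus, which slows the first bond formation and makes the diene itself laborious and sensitive. Both components need several steps each.
- Step economy: the total should exceed that of the chosen plan, and the sequence is less convergent in practice because A3 is the valuable chiral component.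

**Alternative 3:** The cut is the C3–C4 bond. SmI2 (divalent samarium) would reduce the ring A aldehyde of the dialdehyde A6 to a ketyl, which adds to the second aldehyde and closes ring C to the cis-diol A7.
- Better than the chosen plan on mildness: the ring closure runs under neutral, non-acidic conditions that leave the prenyl group and the acetals alone.
- Better on precedent and on the source of chirality: the pinacol closure to cis-diols is a known reaction type, and C2 comes from the chiral pool and not from an untested catalyst.
- Equal on oxidation level: both C3 and C4 arrive oxygenated.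
- Against it: in A6 the hydrogen on C2 is benzylic and α to an aldehyde, so racemisation by enolisation threatens during its preparation and under the samarium alkoxides. The aryl ether between a phenol flanked by formyl and prenyl groups and a secondary benzylic carbon is hard to make with clean inversion. An α-aryloxy aldehyde can lose its aryloxy group reductively with this reagent. The C3 configuration must be induced during the closure, whereas in the chosen plan the trans relation follows from alkene geometry. A7 has two free secondary hydroxyls, so the benzylic one must be oxidised selectively; in the chosen plan O3 and O4 are different from the start.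
- Step economy: equal at best, probably longer because of the protection and oxidation-state changes needed to reach A6.

Key step: step 5

**Remarks on the chemistry**

- No connectivity had to be corrected. Because boron ranks below carbon, the boronate 13 has the descriptors (2S,3S,4S) although its spatial arrangement at C2 and C3 is that of the (2R,3R) target.
- Design choices: both phenols are carried as tert-butyldimethylsilyl ethers. An alkoxymethyl ether next to the cationic carbon could trap the cation through its outer oxygen, and the bulky silyl chloride should distinguish the two ortho hydroxyls of 4 better.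
- O3 is protected as a silyl ether, not as an ester. An ester could take part at a C4 cation and migrate to O4, and would need base for its removal.
- The boronate is made in one step from a purchasable aldehyde.
- Which antipode of the chiral acid leads to the (2S,3S) series of 13 cannot be derived from precedent. The antipode that furnishes this series in the first runs is the one used.

## Route

Step 1
Reactants: 1 2,4,6-trihydroxybenzaldehyde
Product: 2 2,6-dihydroxy-4-methoxybenzaldehyde
Conditions: MeI (1.0 equiv), K2CO3 (1.0 equiv), DMF, 0 °C → rt
Reagents that add atoms: iodomethane, CI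
Why: Williamson O-methylation; the 4-OH is para to the formyl group, the most acidic and not hydrogen-bonded to C=O, so one equivalent of base and MeI should methylate it in preference to the two ortho hydroxyls.

Step 2
Reactants: 2 2,6-dihydroxy-4-methoxybenzaldehyde; 3 prenyl bromide (1-bromo-3-methylbut-2-ene)
Product: 4 2,6-dihydroxy-4-methoxy-3-(3-methylbut-2-en-1-yl)benzaldehyde
Conditions: 10% aq. KOH, 0 °C → rt, slow addition of 3 (1.0 equiv)
Reagents that add atoms: none
Why: C-alkylation of a phloroglucinol-type phenolate in water, where hydrogen bonding to the phenolate oxygens favours attack through carbon; C3 and C5 of 2 are equivalent, so only one mono-C-prenyl product is possible, and SN2 attack at the primary allylic carbon gives the linear prenyl group.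

Step 3
Reactants: 4 2,6-dihydroxy-4-methoxy-3-(3-methylbut-2-en-1-yl)benzaldehyde
Product: 5 6-[(tert-butyldimethylsilyl)oxy]-2-hydroxy-4-methoxy-3-(3-methylbut-2-en-1-yl)benzaldehyde
Conditions: TBSCl (1.05 equiv), imidazole (2 equiv), DMF, 0 °C
Reagents that add atoms: tert-butyldimethylsilyl chloride, CC(C)(C)[Si](C)(C)Cl
Why: Silylation of a phenol; the hydroxyl between formyl and hydrogen is more accessible and more acidic than the one buttressed by the prenyl chain, and the bulky reagent amplifies the difference; the remaining hydroxyl is hindered and hydrogen-bonded to C=O, so the reaction should stop at the mono-ether.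

Step 4
Reactants: 6 4-[(tert-butyldimethylsilyl)oxy]benzaldehyde; 7 bis[(pinacolato)boryl]methane (2,2'-methylenebis(4,4,5,5-tetramethyl-1,3,2-dioxaborolane))
Product: 9 (E)-2-{4-[(tert-butyldimethylsilyl)oxy]phenyl}vinylboronic acid pinacol ester, via lithiated bis(boronate) 8 (not isolated)
Conditions: lithium 2,2,6,6-tetramethylpiperidide (1.2 equiv), 7 (1.2 equiv), THF, 0 °C; then 6, −78 °C → rt
Reagents that add atoms: none
Why: Boron–Wittig olefination: the α-boryl carbanion 8 adds to the aldehyde and the boron–oxygen unit is lost by syn-elimination; the (E)-alkene is expected because the aryl group and the remaining boryl group avoid each other in the four-membered elimination transition state.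

Step 5
Reactants: 5 6-[(tert-butyldimethylsilyl)oxy]-2-hydroxy-4-methoxy-3-(3-methylbut-2-en-1-yl)benzaldehyde; 9 (E)-2-{4-[(tert-butyldimethylsilyl)oxy]phenyl}vinylboronic acid pinacol ester (1.5 equiv); 10 trimethyl orthoformate (1.5 equiv)
Product: 13 (2S,3S,4S)-5-[(tert-butyldimethylsilyl)oxy]-2-{4-[(tert-butyldimethylsilyl)oxy]phenyl}-4,7-dimethoxy-8-(3-methylbut-2-en-1-yl)chroman-3-ylboronic acid pinacol ester (2,3-trans, 2,4-cis), via dimethyl acetal 11 (not isolated), via oxocarbenium ion 12 (not isolated)
Conditions: imidodiphosphoric acid built from two homochiral 3,3'-bis(2,4,6-triethylphenyl)-1,1'-bi-2-naphthol units, [(ArO)2P(=O)]2NH (5 mol %, used as whichever enantiomer delivers the (2S,3S,4S) product), 5 Å molecular sieves, toluene, −20 → 0 °C; Et3N quench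
Reagents that add atoms: none
Why: Proposed new method: the acid turns 5 and 10 into acetal 11 and ionises it to cation 12, which is the O-protonated 4-methoxy ortho-quinone methide, stabilised by the oxygens at C2, C4 and C6 of the former aldehyde and held as a hydrogen-bonded contact ion pair (phenolic OH to phosphoryl oxygen) in the chiral pocket; the closest known reaction types are the achiral acid-catalysed union of salicylaldehydes, orthoformates and styrenes to 2,4-cis-4-alkoxyflavans and chiral phosphoric-acid-type [4+2] reactions of ortho-quinone methides with styrenes, neither of which has used an alkenylboronate or controlled this cation. In 9 the silyloxyphenyl donor and the weakly accepting boryl group place the larger HOMO coefficient on the boron-bearing carbon, which attacks the cationic carbon (C3–C4) while the positive charge that builds at the benzylic carbon is captured by the phenolic oxygen (O1–C2). Ring C thus closes by an asynchronous, suprafacial hetero-[4+2] cycloaddition of inverse electron demand, which in its stepwise limit is a six-membered capture of a benzylic cation by oxygen. C2 and C3 are trans because both bonds form on the same face of the (E)-alkene, and their absolute configuration is decided by which alkene face the chiral anion leaves open. C4 is set by the endo placement of ring B over the cation (2,4-cis, as with styrenes) and is of no consequence for 18, since it becomes the carbonyl carbon. The step needs the regiochemistry (secured by the push–pull polarisation), attack by the styrenyl alkene and not by the less nucleophilic prenyl alkene, and survival of the C–B bond (the pinacol ester is a poor Lewis acid and capture by O1 is intramolecular). The catalyst is chosen only strong enough to ionise the acetal, so that the prenyl alkene next to the free phenol is not protonated, and the silyl ethers cannot trap the cation.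

Step 6
Reactants: 13 the boronate from step 5
Product: 14 (2R,3S,4R)-5-[(tert-butyldimethylsilyl)oxy]-2-{4-[(tert-butyldimethylsilyl)oxy]phenyl}-4,7-dimethoxy-8-(3-methylbut-2-en-1-yl)chroman-3-ol
Conditions: NaBO3·4H2O (4 equiv), THF/H2O (1:1), 0 °C → rt
Reagents that add atoms: sodium perborate (NaBO3·4H2O, drawn as the dimeric peroxoborate), O[B-]1(O)OO[B-](O)(O)OO1.[Na+].[Na+]
Why: Oxidation of the C–B bond: peroxide adds to boron and C3 migrates to oxygen with retention, so the new C3–O bond is trans to ring B; the nucleophilic, mild oxidant should leave the prenyl alkene untouched.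

Step 7
Reactants: 14 the flavan-3-ol from step 6
Product: 15 (2R,3S,4R)-3,5-bis[(tert-butyldimethylsilyl)oxy]-2-{4-[(tert-butyldimethylsilyl)oxy]phenyl}-4,7-dimethoxy-8-(3-methylbut-2-en-1-yl)chromane
Conditions: TBSCl (3 equiv), imidazole (6 equiv), DMF, 40 °C
Reagents that add atoms: tert-butyldimethylsilyl chloride, CC(C)(C)[Si](C)(C)Cl
Why: Silyl ether formation under basic conditions that cannot ionise the C4 ether; a silyl ether on O3 cannot act as a neighbouring group toward a C4 cation, and the excess reagent re-silylates any phenol that the mildly basic step 6 may have bared.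

Step 8
Reactants: 15 the tris-silyl 4-methoxyflavan from step 7
Product: 16 (2R,3S,4RS)-3,5-bis[(tert-butyldimethylsilyl)oxy]-2-{4-[(tert-butyldimethylsilyl)oxy]phenyl}-7-methoxy-8-(3-methylbut-2-en-1-yl)chroman-4-ol (mixture of C4 epimers, used as such)
Conditions: pyridinium p-toluenesulfonate (0.1 equiv), acetone/H2O (5:1), 0.01 M, rt
Reagents that add atoms: water, O
Why: SN1 exchange of a benzylic ether: the C4–OMe bond ionises under very mild acid because the cation is stabilised by O1, O5 and O7, and water in large excess captures it; the silyl ethers should survive, and the C4 epimer mixture is irrelevant because C4 becomes trigonal in the next step.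

Step 9
Reactants: 16 the flavan-4-ol from step 8
Product: 17 (2R,3R)-3,5-bis[(tert-butyldimethylsilyl)oxy]-2-{4-[(tert-butyldimethylsilyl)oxy]phenyl}-7-methoxy-8-(3-methylbut-2-en-1-yl)chroman-4-one
Conditions: Dess–Martin periodinane (1.5 equiv), NaHCO3, CH2Cl2, 0 °C → rt
Reagents that add atoms: none
Why: Dess–Martin oxidation of a secondary benzylic alcohol under buffered, non-basic conditions; the reagent should not attack the prenyl alkene or its activated methylene, and C3, now α to the ketone, is not exposed to base.

Step 10
Reactants: 17 the tris-silyl dihydroflavonol from step 9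
Product: 18 (2R,3R)-3,5-dihydroxy-2-(4-hydroxyphenyl)-7-methoxy-8-(3-methylbut-2-en-1-yl)chroman-4-one (the target)
Conditions: Bu4NF (4 equiv), AcOH (4 equiv), THF, 0 °C → rt
Reagents that add atoms: none
Why: Fluoride-induced cleavage of three silyl ethers; acetic acid buffers the phenoxides and the α-ketol so that C2 and C3 should not epimerise and ring C should not open, and no acid strong enough to add to the prenyl alkene is present.

## Compound list

1 | 2,4,6-trihydroxybenzaldehyde | O=Cc1c(O)cc(O)cc1O | starting material
2 | 2,6-dihydroxy-4-methoxybenzaldehyde | COc1cc(O)c(C=O)c(O)c1 | intermediate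
3 | prenyl bromide (1-bromo-3-methylbut-2-ene) | CC(C)=CCBr | starting material
4 | 2,6-dihydroxy-4-methoxy-3-(3-methylbut-2-en-1-yl)benzaldehyde | COc1cc(O)c(C=O)c(O)c1CC=C(C)C | intermediate
5 | 6-[(tert-butyldimethylsilyl)oxy]-2-hydroxy-4-methoxy-3-(3-methylbut-2-en-1-yl)benzaldehyde | COc1cc(O[Si](C)(C)C(C)(C)C)c(C=O)c(O)c1CC=C(C)C | intermediate
6 | 4-[(tert-butyldimethylsilyl)oxy]benzaldehyde | CC(C)(C)[Si](C)(C)Oc1ccc(C=O)cc1 | starting material
7 | bis[(pinacolato)boryl]methane | CC1(C)OB(CB2OC(C)(C)C(C)(C)O2)OC1(C)C | starting material
8 | lithiated bis[(pinacolato)boryl]methane | [Li]C(B1OC(C)(C)C(C)(C)O1)B1OC(C)(C)C(C)(C)O1 | intermediate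
9 | (E)-2-{4-[(tert-butyldimethylsilyl)oxy]phenyl}vinylboronic acid pinacol ester | CC(C)(C)[Si](C)(C)Oc1ccc(/C=C/B2OC(C)(C)C(C)(C)O2)cc1 | intermediate
10 | trimethyl orthoformate | COC(OC)OC | starting material
11 | dimethyl acetal of 5 | COc1cc(O[Si](C)(C)C(C)(C)C)c(C(OC)OC)c(O)c1CC=C(C)C | intermediate
12 | (E)-O-methyl oxocarbenium ion of 5 (O-protonated 4-methoxy ortho-quinone methide, paired with the catalyst anion) | COc1cc(O[Si](C)(C)C(C)(C)C)c(/C=[O+]/C)c(O)c1CC=C(C)C | intermediate
13 | (2S,3S,4S)-5-[(tert-butyldimethylsilyl)oxy]-2-{4-[(tert-butyldimethylsilyl)oxy]phenyl}-4,7-dimethoxy-8-(3-methylbut-2-en-1-yl)chroman-3-ylboronic acid pinacol ester | COc1cc(O[Si](C)(C)C(C)(C)C)c2c(c1CC=C(C)C)O[C@H](c1ccc(O[Si](C)(C)C(C)(C)C)cc1)[C@@H](B1OC(C)(C)C(C)(C)O1)[C@@H]2OC | intermediate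
14 | (2R,3S,4R)-5-[(tert-butyldimethylsilyl)oxy]-2-{4-[(tert-butyldimethylsilyl)oxy]phenyl}-4,7-dimethoxy-8-(3-methylbut-2-en-1-yl)chroman-3-ol | COc1cc(O[Si](C)(C)C(C)(C)C)c2c(c1CC=C(C)C)O[C@H](c1ccc(O[Si](C)(C)C(C)(C)C)cc1)[C@@H](O)[C@@H]2OC | intermediate
15 | (2R,3S,4R)-3,5-bis[(tert-butyldimethylsilyl)oxy]-2-{4-[(tert-butyldimethylsilyl)oxy]phenyl}-4,7-dimethoxy-8-(3-methylbut-2-en-1-yl)chromane | COc1cc(O[Si](C)(C)C(C)(C)C)c2c(c1CC=C(C)C)O[C@H](c1ccc(O[Si](C)(C)C(C)(C)C)cc1)[C@@H](O[Si](C)(C)C(C)(C)C)[C@@H]2OC | intermediate
16 | (2R,3S,4RS)-3,5-bis[(tert-butyldimethylsilyl)oxy]-2-{4-[(tert-butyldimethylsilyl)oxy]phenyl}-7-methoxy-8-(3-methylbut-2-en-1-yl)chroman-4-ol | COc1cc(O[Si](C)(C)C(C)(C)C)c2c(c1CC=C(C)C)O[C@H](c1ccc(O[Si](C)(C)C(C)(C)C)cc1)[C@@H](O[Si](C)(C)C(C)(C)C)C2O | intermediate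
17 | (2R,3R)-3,5-bis[(tert-butyldimethylsilyl)oxy]-2-{4-[(tert-butyldimethylsilyl)oxy]phenyl}-7-methoxy-8-(3-methylbut-2-en-1-yl)chroman-4-one | COc1cc(O[Si](C)(C)C(C)(C)C)c2c(c1CC=C(C)C)O[C@H](c1ccc(O[Si](C)(C)C(C)(C)C)cc1)[C@@H](O[Si](C)(C)C(C)(C)C)C2=O | intermediate
18 | (2R,3R)-3,5-dihydroxy-2-(4-hydroxyphenyl)-7-methoxy-8-(3-methylbut-2-en-1-yl)chroman-4-one | COc1cc(O)c2c(c1CC=C(C)C)O[C@H](c1ccc(O)cc1)[C@@H](O)C2=O | target

## Step count and least certain steps

Total: 10 steps. Longest linear sequence: 9 steps (steps 1, 2, 3, 5, 6, 7, 8, 9, 10); step 4 is the single step of the second branch.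

**Step 5 (key step, proposed new method).** Three processes are the most likely to go wrong.
- Loss of boron: the benzylic cation formed after the first bond is β to boron and may expel the boryl group in an ipso substitution instead of being captured by O1. That would lead after cyclisation to a boron-free flavene.
- Poor facial selectivity: the cation is strongly delocalised and may pair only loosely with the chiral anion.
- Acid-induced closure of the prenyl chain onto the neighbouring free phenol.

The fallback uses known chemistry only; it sets out from 4 and comes back at 18.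
- 4 is protected at the unhindered hydroxyl (MOMCl, iPr2NEt, CH2Cl2) to give 2-hydroxy-4-methoxy-6-(methoxymethoxy)-3-(3-methylbut-2-en-1-yl)benzaldehyde F1.
- The remaining phenol is allylated (allyl bromide, K2CO3, DMF) to give 2-(allyloxy)-4-methoxy-6-(methoxymethoxy)-3-(3-methylbut-2-en-1-yl)benzaldehyde F2.
- MeMgBr (THF, 0 °C) gives the racemic carbinol 1-[2-(allyloxy)-4-methoxy-6-(methoxymethoxy)-3-(3-methylbut-2-en-1-yl)phenyl]ethanol F3.
- Dess–Martin periodinane gives the acetophenone 1-[2-(allyloxy)-4-methoxy-6-(methoxymethoxy)-3-(3-methylbut-2-en-1-yl)phenyl]ethanone F4.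
- Claisen–Schmidt condensation with purchased 4-(methoxymethoxy)benzaldehyde (KOH, EtOH) gives the (E)-chalcone (E)-1-[2-(allyloxy)-4-methoxy-6-(methoxymethoxy)-3-(3-methylbut-2-en-1-yl)phenyl]-3-[4-(methoxymethoxy)phenyl]prop-2-en-1-one F5.
- Juliá–Colonna epoxidation (poly-L-leucine, urea–hydrogen peroxide, DBU, THF) attacks only the enone and should give the trans-epoxy ketone [2-(allyloxy)-4-methoxy-6-(methoxymethoxy)-3-(3-methylbut-2-en-1-yl)phenyl]{(2R,3S)-3-[4-(methoxymethoxy)phenyl]oxiran-2-yl}methanone F6.
- Pd(PPh3)4 (zerovalent palladium) and morpholine in THF remove the allyl group. The phenol set free next to the prenyl chain opens the epoxide at the benzylic carbon with inversion (pyridinium p-toluenesulfonate in CH2Cl2 if the ring does not close on its own) to give (2R,3R)-3-hydroxy-7-methoxy-5-(methoxymethoxy)-2-[4-(methoxymethoxy)phenyl]-8-(3-methylbut-2-en-1-yl)chroman-4-one F7.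
- HCl in MeOH at room temperature cleaves the two aryl acetals and gives 18.

**Step 2.** O-alkylation and a second C-alkylation compete with the wanted mono-C-prenylation, because the phenolate is ambident and the product is as nucleophilic as the substrate. The fallback sets out from 2 and comes back at 4. Mono-iodination (N-iodosuccinimide, MeCN, 0 °C; the two free ring positions are equivalent) gives 2,6-dihydroxy-3-iodo-4-methoxybenzaldehyde F8. Stille coupling with tributyl(3-methylbut-2-en-1-yl)stannane (Pd(PPh3)4, zerovalent palladium, DMF, 80 °C) then places the linear prenyl group on that carbon and gives 4.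

**Step 3.** The discrimination between the two ortho hydroxyls may be incomplete, since it rests only on the steric and acidity difference caused by the prenyl chain. The fallback sets out from 2 and comes back at 5, bypassing steps 2 and 3.
- 2, whose two hydroxyls are equivalent, is mono-silylated (TBSCl 1.0 equiv, imidazole, DMF) to give 2-[(tert-butyldimethylsilyl)oxy]-6-hydroxy-4-methoxybenzaldehyde F9.
- The remaining phenol is converted with tert-butyl 2-methylbut-3-en-2-yl carbonate and Pd(PPh3)4 (zerovalent palladium, THF, 0 °C) into the tertiary allyl ether 2-[(tert-butyldimethylsilyl)oxy]-4-methoxy-6-[(2-methylbut-3-en-2-yl)oxy]benzaldehyde F10.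
- Aromatic Claisen rearrangement (toluene, 110 °C, or Eu(fod)3 at lower temperature) moves the allyl unit to the only free ortho carbon with inversion of its ends. The prenyl group is then necessarily next to the free hydroxyl, which is 5.

**Step 8.** The C4 cation may be captured by C6 of a second molecule instead of by water (oligomerisation, which is why the step is run dilute). It may also lose a proton toward the flavene, or a silyl group may migrate from O3 to O4 once the C4 hydroxyl is free. The fallback sets out from 15 and comes back at 17, bypassing 16 and step 9. Oxidative cleavage of the benzylic methyl ether with DDQ in CH2Cl2/pH 7 buffer at 0 °C removes hydride from C4, and the hemiketal formed with water collapses to the ketone. This is kept as a fallback because the C1'' methylene of the prenyl chain could also be attacked.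

## Further compounds

F1 | step 5 | 2-hydroxy-4-methoxy-6-(methoxymethoxy)-3-(3-methylbut-2-en-1-yl)benzaldehyde | COc1cc(OCOC)c(C=O)c(O)c1CC=C(C)C
F2 | step 5 | 2-(allyloxy)-4-methoxy-6-(methoxymethoxy)-3-(3-methylbut-2-en-1-yl)benzaldehyde | COc1cc(OCOC)c(C=O)c(OCC=C)c1CC=C(C)C
F3 | step 5 | 1-[2-(allyloxy)-4-methoxy-6-(methoxymethoxy)-3-(3-methylbut-2-en-1-yl)phenyl]ethanol (racemic) | COc1cc(OCOC)c(C(C)O)c(OCC=C)c1CC=C(C)C
F4 | step 5 | 1-[2-(allyloxy)-4-methoxy-6-(methoxymethoxy)-3-(3-methylbut-2-en-1-yl)phenyl]ethanone | COc1cc(OCOC)c(C(C)=O)c(OCC=C)c1CC=C(C)C
F5 | step 5 | (E)-1-[2-(allyloxy)-4-methoxy-6-(methoxymethoxy)-3-(3-methylbut-2-en-1-yl)phenyl]-3-[4-(methoxymethoxy)phenyl]prop-2-en-1-one | COc1cc(OCOC)c(C(=O)/C=C/c2ccc(OCOC)cc2)c(OCC=C)c1CC=C(C)C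
F6 | step 5 | [2-(allyloxy)-4-methoxy-6-(methoxymethoxy)-3-(3-methylbut-2-en-1-yl)phenyl]{(2R,3S)-3-[4-(methoxymethoxy)phenyl]oxiran-2-yl}methanone | COc1cc(OCOC)c(C(=O)[C@@H]2O[C@H]2c2ccc(OCOC)cc2)c(OCC=C)c1CC=C(C)C
F7 | step 5 | (2R,3R)-3-hydroxy-7-methoxy-5-(methoxymethoxy)-2-[4-(methoxymethoxy)phenyl]-8-(3-methylbut-2-en-1-yl)chroman-4-one | COc1cc(OCOC)c2c(c1CC=C(C)C)O[C@H](c1ccc(OCOC)cc1)[C@@H](O)C2=O
F8 | step 2 | 2,6-dihydroxy-3-iodo-4-methoxybenzaldehyde | COc1cc(O)c(C=O)c(O)c1I
F9 | step 3 | 2-[(tert-butyldimethylsilyl)oxy]-6-hydroxy-4-methoxybenzaldehyde | COc1cc(O)c(C=O)c(O[Si](C)(C)C(C)(C)C)c1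
F10 | step 3 | 2-[(tert-butyldimethylsilyl)oxy]-4-methoxy-6-[(2-methylbut-3-en-2-yl)oxy]benzaldehyde | COc1cc(O[Si](C)(C)C(C)(C)C)c(C=O)c(OC(C)(C)C=C)c1
F0 | step 8 | none | none
A1 | alternative 1 | (2R,3R)-2-acetoxy-3-(4-acetoxyphenyl)-3-[3,5-dimethoxy-2-(3-methylbut-2-en-1-yl)phenoxy]propanoic acid | COc1cc(OC)cc(c1CC=C(C)C)O[C@H](c1ccc(OC(C)=O)cc1)[C@@H](OC(C)=O)C(=O)O
A2 | alternative 1 | (2R,3R)-3,4'-di-O-acetyl-5,7-di-O-methyl-8-prenyldihydrokaempferol | COc1cc(OC)c2c(c1CC=C(C)C)O[C@H](c1ccc(OC(C)=O)cc1)[C@@H](OC(C)=O)C2=O
A3 | alternative 2 | (2R,3R)-5-bromo-3-(methoxymethoxy)-2-[4-(methoxymethoxy)phenyl]-2,3-dihydro-4H-pyran-4-one | O=C1C(Br)=CO[C@H](c2ccc(OCOC)cc2)[C@H]1OCOC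
A4 | alternative 2 | {[(1E,3Z)-1,3-dimethoxy-7-methylocta-1,3,6-trien-1-yl]oxy}trimethylsilane | C[Si](C)(C)O/C(OC)=C/C(OC)=C/CC=C(C)C
A5 | alternative 2 | (2R,3R)-7-O-methyl-3,4'-bis-O-(methoxymethyl)-8-prenyldihydrokaempferol | COc1cc(O)c2c(c1CC=C(C)C)O[C@H](c1ccc(OCOC)cc1)[C@@H](OCOC)C2=O
A6 | alternative 3 | 4-methoxy-6-(methoxymethoxy)-2-{(1R)-1-[4-(methoxymethoxy)phenyl]-2-oxoethoxy}-3-(3-methylbut-2-en-1-yl)benzaldehyde | COc1cc(OCOC)c(C=O)c(c1CC=C(C)C)O[C@H](c1ccc(OCOC)cc1)C=O
A7 | alternative 3 | (2R,3S,4S)-7-methoxy-5-(methoxymethoxy)-2-[4-(methoxymethoxy)phenyl]-8-(3-methylbut-2-en-1-yl)chromane-3,4-diol | COc1cc(OCOC)c2c(c1CC=C(C)C)O[C@H](c1ccc(OCOC)cc1)[C@@H](O)[C@H]2O
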